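**Plan**

- Retrosynthesis: (i) the two carbinol C–H bonds and the oxirane of the oxygenated ring are taken back to a 4-methoxyphenol; (ii) the C11–aryl bond is cut (B-alkyl Suzuki–Miyaura coupling of a 7,9(11)-diene); (iii) the C3–C4 bond of ring A is cut after a C1=C2 double bond is added, so that ring A unfolds to a C1-vinyl δ-lactone (O–C1, C18(=O)–C4) fused to ring B; (iv) the C1–C10 bond (aldol) and the C4 side chain lead back to (R)-carvone.
- Enabling feature: C4 is a quaternary carbon that carries the carboxyl group and is joined to C1 through C5–C10, so C18–C4/C3–C2=C1 is the retron of an ester-enolate Claisen rearrangement and its allyl ester is a six-membered lactone.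
- Forward order: ring B (from carvone) → temporary lactone ring → ring A by the [3,3] shift → aryl ring joined at C11 → C1=C2 saturated → arene dearomatised to the epoxy-diol ring.
- Stereochemistry: C5 from (R)-carvone; C10 by attack anti to the C5 side chain; C1 by chelation-controlled reduction, relayed to C4 suprafacially; C9 by α-face hydroboration; the oxirane by a chiral phase-transfer catalyst; both carbinols by epoxide-directed iBu2AlH reduction.

Key step: step 9

Remark on locants: the decalin is numbered as in the target (ring A C1–C5 and C10, ring B C5–C10, C11 the CH2 link, C18 the carboxyl carbon on C4); the oxygenated ring is C1'–C6' (C1' bears C11, C2' oxirane CH, C3' and C6' carbinol carbons, C4' bears CH3, C5' =CH); β is the face of the C10 methyl of the target. Centres that are mixtures and are erased later (C4 in 3–11, C9 in 3, C1 in 7) carry no stereo label in the SMILES.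

Assumption: one of the pseudoenantiomeric N-benzylcinchoninium and N-benzylcinchonidinium chlorides is taken to direct the peroxide to the enone face that gives the target's oxirane; the sense of induction is to be established on the first run.

**Route**

Step 1
Reactants: 1 (R)-(−)-carvone
Product: 2 trans-6-methylcarvone
Conditions: LiN(iPr)2, THF, −78 °C; MeI, −78 → 0 °C
Reagents that add atoms: iodomethane, CI
Why: Kinetic deprotonation at C10, the only sp3 α-carbon of the enone, and methylation of the enolate anti to the C5 isopropenyl group (ketone enolate alkylation); the C10 configuration is of no consequence because the centre is re-enolised in step 5.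

Step 2
Reactants: 2 trans-6-methylcarvone
Product: 3 diol
Conditions: 9-BBN (2.5 equiv), THF, 0 °C → rt; then NaOH, H2O2, 0 °C
Reagents that add atoms: hydrogen peroxide, OO
Why: Anti-Markovnikov hydroboration–oxidation of the 1,1-disubstituted isopropenyl alkene, with the excess borane also reducing the enone carbonyl 1,2 while the trisubstituted C7=C8 bond stays inert; the new centres at C4 and C9 are erased in steps 9 and 3.

Step 3
Reactants: 3 diol
Product: 4 keto acid
Conditions: CrO3, H2SO4, acetone/H2O, 0 °C
Reagents that add atoms: water, O
Why: Jones oxidation takes the primary alcohol to the carboxylic acid through the aldehyde hydrate and returns the allylic alcohol to the enone.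

Step 4
Reactants: 4 keto acid
Product: 5 keto methyl ester
Conditions: MeI, K2CO3, DMF, rt
Reagents that add atoms: iodomethane, CI
Why: O-alkylation of the carboxylate gives the methyl ester, which tolerates the amide base of step 5 and later serves as the acyl donor for lactonisation.

Step 5
Reactants: 5 keto methyl ester; 6 acrolein
Product: 7 aldol adduct
Conditions: LiN(SiMe3)2, THF, −78 °C; acrolein, −78 °C; AcOH quench at −78 °C
Reagents that add atoms: none
Why: LiN(SiMe3)2 enolises the ketone toward C10 (the ester α-hydrogen is too weakly acidic for this base) and the tetrasubstituted enolate adds 1,2 to acrolein (aldol addition) on the face anti to the C5 side chain, which fixes C10 with its methyl β; the carbinol configuration is irrelevant because C1 is oxidised in step 6.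

Step 6
Reactants: 7 aldol adduct
Product: 8 vinyl diketone
Conditions: Dess–Martin periodinane, CH2Cl2, 0 °C → rt
Reagents that add atoms: none
Why: Dess–Martin oxidation of the allylic alcohol under neutral conditions gives the non-enolisable 1,3-diketone without retro-aldol cleavage.

Step 7
Reactants: 8 vinyl diketone
Product: 10 vinyl lactone, via hydroxy ester 9 (not isolated)
Conditions: Zn(BH4)2, Et2O, −78 → −30 °C; 1 M HCl (aq), 0 °C; then pyridinium p-toluenesulfonate (cat.), toluene, 70 °C
Reagents that add atoms: none
Why: Zn(BH4)2 bridges the C1 and C9 carbonyl oxygens and delivers hydride 1,2 to the more reactive exocyclic vinyl ketone from the chelate face that carries only the C10 methyl, away from the C5 methine (chelation-controlled reduction), which should give the 1S carbinol; acid then closes the δ-lactone by transesterification with loss of methanol.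

Step 8
Reactants: 10 vinyl lactone
Product: 11 diene lactone
Conditions: Zn, CH2Br2, TiCl4, THF/CH2Cl2, 0 °C → rt
Reagents that add atoms: dibromomethane, BrCBr
Why: Takai–Lombardo methylenation converts the hindered C9 ketone into the exocyclic alkene with a non-basic reagent that spares the lactone and the C1 centre, and removes the only other enolisable carbonyl before the key step.

Step 9
Reactants: 11 diene lactone
Product: 14 trienoic acid, via silyl ketene acetal 12 (not isolated), via silyl ester 13 (not isolated)
Conditions: LiN(iPr)2, t-BuMe2SiCl, DMPU, THF, −78 °C; xylene, 140 °C (sealed); then AcOH/THF/H2O, rt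
Reagents that add atoms: tert-butylchlorodimethylsilane, CC(C)(C)[Si](C)(C)Cl (silicon present in 12 and 13 only)
Why: Enolisation with in situ silylation converts the lactone into its cyclic O-silyl ketene acetal 12 (C4=C18(OSi)–O–C1), and on heating the C4 terminus of the ketene acetal and the C3 terminus of the C1 vinyl group unite in a concerted [3,3]-sigmatropic (Ireland–Claisen) shift that forms C3–C4, breaks C1–O, moves the alkene to C1=C2 and turns the lactone carbonyl into the C4 carboxyl (silyl ester 13, cleaved on work-up). The closest known reaction type is the Ireland–Claisen rearrangement of lactone silyl ketene acetals that carry an alkenyl group on the carbinol carbon, which turns δ-lactones into cyclohex-3-enecarboxylic acids and 6-alkenyl-1,4-dioxan-2-ones into dihydropyran-2-carboxylic acids. Ring A closes as a six-membered carbocycle by this pericyclic exchange of the O–C18 bridge for the C2–C3 bridge through a boat-shaped six-atom array (C4, C18, O, C1, C2, C3) enforced by the two-carbon C5–C10 tether, so exo/endo labels do not apply and no other ring size can form. C4 is the only new stereocentre and is fixed by the suprafacial course: the vinyl group lies on the β face of the lactone ring (cis to the C10 methyl, as set by the 1S carbinol of step 7), C3 therefore bonds to the β face of the trigonal C4, and the carboxyl carbon is left α (equatorial) with the methyl β (axial); the C4 epimers of 11 converge because C4 is planar in 12, whereas the C1 epimer would give the C4 epimer. The step needs enolisation at C4 only and rearrangement in preference to breakdown of the ketene acetal, which the substrate secures by having its sole acidic C–H at C4 (the C9 ketone is gone since step 8) and by silylation at −78 °C; because the trans ring fusion locks the lactone half-chair with the vinyl group equatorial, the shift must pass through the boat form of the lactone ring with vinyl and C10 methyl nearly eclipsed, which is why 140 °C is specified.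

Step 10
Reactants: 14 trienoic acid
Product: 15 4-methoxybenzyl ester
Conditions: 4-MeOC6H4CH2Cl, K2CO3, Bu4NI (cat.), DMF, rt
Reagents that add atoms: 4-methoxybenzyl chloride, COc1ccc(CCl)cc1
Why: O-alkylation of the hindered carboxylate gives the 4-methoxybenzyl ester, which masks the acid through the borane, base and phase-transfer steps and falls to acid in step 16.

Step 11
Reactants: 16 4-methoxy-3-methylphenol
Product: 17 2-bromo-4-methoxy-5-methylphenol
Conditions: N-bromosuccinimide, MeCN, 0 °C
Reagents that add atoms: N-bromosuccinimide, O=C1CCC(=O)N1Br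
Why: Electrophilic aromatic bromination is directed by the phenolic hydroxyl to its free ortho position para to the methyl group, the other ortho position being flanked by that methyl group.

Step 12
Reactants: 15 4-methoxybenzyl ester; 17 2-bromo-4-methoxy-5-methylphenol
Product: 19 coupled phenol, via alkylborane 18 (not isolated)
Conditions: 9-BBN, THF, 0 °C → rt; then 17, Pd(OAc)2 (5 mol %), 2-dicyclohexylphosphino-2',6'-dimethoxybiphenyl (10 mol %), K3PO4 (aq), THF, 60 °C
Reagents that add atoms: 9-borabicyclo[3.3.1]nonane, B1C2CCCC1CCC2 (boron present in 18 only)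
Why: 9-BBN adds to the terminal C11 of the diene from the α face, anti to the axial C10 methyl, which sets C9 (9α-H) while the C1=C2 and C7=C8 bonds stay intact, and the primary alkylborane is joined to the aryl bromide by B-alkyl Suzuki–Miyaura coupling.

Step 13
Reactants: 19 coupled phenol
Product: 20 ring A saturated phenol
Conditions: 2-nitrobenzenesulfonyl hydrazide, Et3N, CH2Cl2, rt
Reagents that add atoms: none
Why: Diimide generated in situ transfers hydrogen to the cis-disubstituted C1=C2 bond much faster than to the trisubstituted C7=C8 bond and leaves the benzylic ester and the arene untouched (diimide reduction).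

Step 14
Reactants: 20 ring A saturated phenol
Product: 21 quinone monoketal
Conditions: PhI(OAc)2, MeOH, 0 °C
Reagents that add atoms: methanol, CO
Why: Oxidative dearomatisation of the 4-methoxyphenol by PhI(OAc)2 in methanol traps the cation at the methoxy-bearing carbon and gives the quinone monoketal, which places the ketone (C6') next to the C11-bearing carbon C1'.

Step 15
Reactants: 21 quinone monoketal
Product: 22 epoxy ketal
Conditions: t-BuOOH, NaOH (aq), N-benzylcinchoninium or N-benzylcinchonidinium chloride (10 mol %; the pseudoenantiomer that gives the target's oxirane), toluene, 0 °C → rt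
Reagents that add atoms: tert-butyl hydroperoxide, CC(C)(C)OO
Why: Weitz–Scheffer epoxidation in which the hydroperoxide anion adds to C2', the only unsubstituted β-carbon of the cross-conjugated dienone (C4' carries a methyl group), and the chiral ammonium ion pair selects the enone face so that the C1'–C2' oxirane should form with the target's configuration (asymmetric phase-transfer epoxidation of a quinone monoketal).

Step 16
Reactants: 22 epoxy ketal
Product: 23 epoxyquinone acid
Conditions: CF3CO2H, H2O, anisole, CH2Cl2, 0 °C
Reagents that add atoms: water, O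
Why: Aqueous acid hydrolyses the dimethyl ketal to the C3' ketone and cleaves the 4-methoxybenzyl ester through the benzylic cation, which anisole captures, while the oxirane flanked by two carbonyl groups resists opening.

Step 17
Reactants: 23 epoxyquinone acid
Product: 24 target CNP0358222.2
Conditions: iBu2AlH (5 equiv), THF, −78 °C; potassium sodium tartrate (aq)
Reagents that add atoms: none
Why: iBu2AlH reduces both enedione carbonyls 1,2 at −78 °C after coordination to the oxirane oxygen, so hydride arrives on the epoxide face and both new hydroxyls (C3' and C6') should come out trans to the oxirane and cis to each other, while the aluminium carboxylate is not reduced (epoxide-directed ketone reduction).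

**Compound list**

1 | (R)-(−)-carvone, (5R)-2-methyl-5-(prop-1-en-2-yl)cyclohex-2-en-1-one | CC1=CC[C@H](CC1=O)C(C)=C | starting material
2 | trans-6-methylcarvone, (5R,6S)-2,6-dimethyl-5-(prop-1-en-2-yl)cyclohex-2-en-1-one (C10 methyl α, trans to the isopropenyl group) | CC1=CC[C@H]([C@H](C)C1=O)C(C)=C | intermediate
3 | diol, 5-(1-hydroxypropan-2-yl)-2,6-dimethylcyclohex-2-en-1-ol, C5 and C10 as in 2, epimers at C9 and C4 | CC1=CC[C@H]([C@H](C)C1O)C(C)CO | intermediate
4 | keto acid, 2-(2,4-dimethyl-3-oxocyclohex-4-en-1-yl)propanoic acid, C5 and C10 as in 2, epimers at C4 | CC1=CC[C@H]([C@H](C)C1=O)C(C)C(=O)O | intermediate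
5 | keto methyl ester, methyl ester of 4 | CC1=CC[C@H]([C@H](C)C1=O)C(C)C(=O)OC | intermediate
6 | acrolein (prop-2-enal) | C=CC=O | starting material
7 | aldol adduct, methyl 2-[2-(1-hydroxyprop-2-enyl)-2,4-dimethyl-3-oxocyclohex-4-en-1-yl]propanoate; C10 quaternary with CH3 β and C1 α (trans to the C5 side chain); epimers at C1 and C4 | CC1=CC[C@@H](C(C)C(=O)OC)[C@](C)(C(O)C=C)C1=O | intermediate
8 | vinyl diketone, 7 with C1 oxidised to the ketone (C10 acryloyl group) | CC1=CC[C@@H](C(C)C(=O)OC)[C@](C)(C(=O)C=C)C1=O | intermediate
9 | hydroxy ester, (1S)-allylic alcohol from 8 | CC1=CC[C@@H](C(C)C(=O)OC)[C@](C)([C@@H](O)C=C)C1=O | intermediate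
10 | vinyl lactone, δ-lactone (O–C1, C18(=O)–C4) trans-fused at C5/C10 to the ring B enone (C9=O, C7=C8, 8-CH3); 1S, vinyl cis to the β-methyl on C10; epimers at C4 | CC1=CC[C@H]2C(C)C(=O)O[C@@H](C=C)[C@]2(C)C1=O | intermediate
11 | diene lactone, 10 with C9=C11H2 in place of the ketone | C=C1C(C)=CC[C@@H]2[C@]1(C)[C@H](C=C)OC(=O)C2C | intermediate
12 | silyl ketene acetal, cyclic O-tert-butyldimethylsilyl ketene acetal of 11 (C4=C18(OSi)–O–C1) | C=C1C(C)=CC[C@@H]2[C@]1(C)[C@H](C=C)OC(O[Si](C)(C)C(C)(C)C)=C2C | intermediate
13 | silyl ester, tert-butyldimethylsilyl ester of 14 | C=C1C(C)=CC[C@@H]2[C@]1(C)C=CC[C@@]2(C)C(=O)O[Si](C)(C)C(C)(C)C | intermediate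
14 | trienoic acid, trans-fused decalin with C1=C2, C7=C8 (8-CH3) and C9=C11H2; 10β-CH3, 5α-H, 4β-CH3, 4α-CO2H | C=C1C(C)=CC[C@@H]2[C@]1(C)C=CC[C@@]2(C)C(=O)O | intermediate
15 | 4-methoxybenzyl ester of 14 | C=C1C(C)=CC[C@@H]2[C@]1(C)C=CC[C@@]2(C)C(=O)OCc3ccc(OC)cc3 | intermediate
16 | 4-methoxy-3-methylphenol | COc1ccc(O)cc1C | starting material
17 | 2-bromo-4-methoxy-5-methylphenol | COc1cc(Br)c(O)cc1C | intermediate
18 | alkylborane, B-(C11-alkyl)-9-borabicyclo[3.3.1]nonane from 15 (9α-H) | C(B1C2CCCC1CCC2)[C@H]1C(C)=CC[C@@H]2[C@]1(C)C=CC[C@@]2(C)C(=O)OCc3ccc(OC)cc3 | intermediate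
19 | coupled phenol, C11 bonded to C2 of 4-methoxy-5-methylphenol (ortho to OH); C1=C2 and C7=C8 retained; 9α-H; 4-methoxybenzyl ester | COc1cc(C[C@H]2C(C)=CC[C@@H]3[C@]2(C)C=CC[C@@]3(C)C(=O)OCc2ccc(OC)cc2)c(O)cc1C | intermediate
20 | ring A saturated phenol, 1,2-dihydro-19 | COc1cc(C[C@H]2C(C)=CC[C@@H]3[C@]2(C)CCC[C@@]3(C)C(=O)OCc2ccc(OC)cc2)c(O)cc1C | intermediate
21 | quinone monoketal, 4,4-dimethoxy-5-methylcyclohexa-2,5-dien-1-one bearing C11 at its C2 (C6' ketone, C3' dimethyl ketal) | COC1(OC)C=C(C[C@H]2C(C)=CC[C@@H]3[C@]2(C)CCC[C@@]3(C)C(=O)OCc2ccc(OC)cc2)C(=O)C=C1C | intermediate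
22 | epoxy ketal, 21 with the C1'–C2' oxirane in the target's configuration | CC1=CC(=O)[C@]2(C[C@H]3C(C)=CC[C@@H]4[C@]3(C)CCC[C@@]4(C)C(=O)OCc3ccc(OC)cc3)O[C@@H]2C1(OC)OC | intermediate
23 | epoxyquinone acid, C3' and C6' ketones, C1'–C2' oxirane, free C18 acid | CC1=CC(=O)[C@]2(C[C@H]3C(C)=CC[C@@H]4[C@]3(C)CCC[C@@]4(C)C(=O)O)O[C@@H]2C1=O | intermediate
24 | CNP0358222.2 | CC1=C[C@@H](O)[C@]2(C[C@H]3C(C)=CC[C@@H]4[C@]3(C)CCC[C@@]4(C)C(=O)O)O[C@@H]2[C@H]1O | target

**Count and risks**

Total step count: 17. Longest linear sequence: 16 (steps 1–10 and 12–17, from (R)-carvone).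

Steps most likely to fail:

1. Step 9. The shift must pass through the boat form of the lactone ring with the C1 vinyl and C10 methyl groups nearly eclipsed, so breakdown of the silyl ketene acetal (desilylation, ketene-forming fragmentation, ionisation of the allylic C1–O bond) may outrun the rearrangement. The fallback closes ring A at the same bond by enolate alkylation; it sets out from 4 and returns at 20. Keto acid 4 is esterified with 4-methoxybenzyl chloride and K2CO3 to the 4-methoxybenzyl keto ester F1. Its C10 enolate (LiN(iPr)2, DMPU) is alkylated with 1-chloro-3-iodopropane anti to the C5 side chain to give the 3-chloropropyl ketone F2. Takai–Lombardo methylenation gives the chloropropyl diene F3, and NaI in acetone gives the iodopropyl diene F4. KN(SiMe3)2 then forms the C4 ester enolate, which displaces iodide (6-exo-tet) to give the bicyclic diene ester F5. The enolate rotamer with C5–H in the enolate plane (allylic strain) should place the ester equatorial. Hydroboration of F5 and Suzuki–Miyaura coupling with 17 as in step 12 gives 20.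

2. Step 15. Facial selectivity of the peroxide addition may be poor, since the resident stereocentres are remote and an uncatalysed background epoxidation competes. The fallback uses an auxiliary; it sets out from 21 and returns at 23. Transketalisation of 21 with threo-hydrobenzoin of the enantiomeric series that leads to the target's oxirane (BF3·OEt2, CH2Cl2) gives the C2-symmetric spiro-ketal dienone F6. Epoxidation with t-BuOOH and DBU under control of the ketal gives the spiro-ketal epoxide F7. Aqueous CF3CO2H with anisole then removes ketal and ester to give 23.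

3. Step 7. Reduction of the C9 enone may compete, or chelation may be incomplete, giving the C1 epimer that step 9 would carry into the C4 epimer. The fallback uses reagent control on an alkynyl ketone; it sets out from 5 and returns at 10. The C10 enolate of 5 (LiN(SiMe3)2) adds to 3-(trimethylsilyl)propynal to give the propargylic aldol F8, and Dess–Martin oxidation gives the alkynyl diketone F9. Corey–Bakshi–Shibata reduction with (R)-1-methyl-3,3-diphenyl-tetrahydro-1H,3H-pyrrolo[1,2-c][1,3,2]oxazaborole and catecholborane (quaternary C10 as the large, alkynyl as the small substituent) gives the configured propargylic alcohol F10. Acid lactonisation gives the silylalkynyl lactone F11, and Bu4NF/AcOH gives the ethynyl lactone F12. Semihydrogenation (H2, Pd/CaCO3 poisoned with Pb(OAc)2, quinoline) gives 10.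

Further compounds
F1 | step 9 | 4-methoxybenzyl ester of keto acid 4 | CC1=CC[C@H]([C@H](C)C1=O)C(C)C(=O)OCc2ccc(OC)cc2
F2 | step 9 | C10 3-chloropropyl ketone (CH3 β, chloropropyl α) | CC1=CC[C@@H](C(C)C(=O)OCc2ccc(OC)cc2)[C@](C)(CCCCl)C1=O
F3 | step 9 | chloropropyl diene (C9=C11H2) | C=C1C(C)=CC[C@@H](C(C)C(=O)OCc2ccc(OC)cc2)[C@]1(C)CCCCl
F4 | step 9 | iodopropyl diene | C=C1C(C)=CC[C@@H](C(C)C(=O)OCc2ccc(OC)cc2)[C@]1(C)CCCI
F5 | step 9 | bicyclic diene ester (1,2-dihydro-15) | C=C1C(C)=CC[C@@H]2[C@]1(C)CCC[C@@]2(C)C(=O)OCc3ccc(OC)cc3
F6 | step 15 | threo-hydrobenzoin spiro-ketal dienone (configuration of the auxiliary not encoded in the SMILES of F6 and F7) | CC1=CC(=O)C(C[C@H]3C(C)=CC[C@@H]4[C@]3(C)CCC[C@@]4(C)C(=O)OCc3ccc(OC)cc3)=CC12OC(c3ccccc3)C(c3ccccc3)O2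
F7 | step 15 | spiro-ketal epoxide | CC1=CC(=O)[C@]2(C[C@H]3C(C)=CC[C@@H]4[C@]3(C)CCC[C@@]4(C)C(=O)OCc3ccc(OC)cc3)O[C@@H]2C15OC(c3ccccc3)C(c3ccccc3)O5
F8 | step 7 | propargylic aldol (epimers at C1 and C4) | CC1=CC[C@@H](C(C)C(=O)OC)[C@](C)(C(O)C#C[Si](C)(C)C)C1=O
F9 | step 7 | alkynyl diketone | CC1=CC[C@@H](C(C)C(=O)OC)[C@](C)(C(=O)C#C[Si](C)(C)C)C1=O
F10 | step 7 | configured propargylic alcohol | CC1=CC[C@@H](C(C)C(=O)OC)[C@](C)([C@@H](O)C#C[Si](C)(C)C)C1=O
F11 | step 7 | silylalkynyl lactone | CC1=CC[C@H]2C(C)C(=O)O[C@@H](C#C[Si](C)(C)C)[C@]2(C)C1=O
F12 | step 7 | ethynyl lactone | CC1=CC[C@H]2C(C)C(=O)O[C@@H](C#C)[C@]2(C)C1=O
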